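## The problem

Target 19 is a trans-2-aryl-3-aroyl-2,3-dihydrobenzofuran whose dihydrofuran ring is fused to a phloroglucinol-type benzene ring (ring A) across C3a–C7a. Ring A is pentasubstituted: O1 at C7a lies between the carbon substituents at C3a (C3 of the furan) and C7 (the 2-arylacryloyl group), free hydroxyls stand at C4 and C6, and only C5 carries hydrogen. C5 and C7 of such a ring are almost equally activated, so this pattern cannot be left to a late electrophilic substitution. The two adjacent stereocentres, C2 (R) and C3 (R), are trans. C3 is benzylic and α to the benzoyl carbonyl and will epimerise, so the absolute configuration has to be set at the ether carbon C2, and C3 can then settle trans under thermodynamic control. Four features limit the reagents: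

- the 2-arylacryloyl unit, a Michael acceptor next to the C6 hydroxyl (closure to an isoflavanone under base) whose alkene rules out hydrogenolysis;
- the β-aryloxy ketone O1–C2–C3–C=O;
- the acid-labile benzylic C2–O1 bond to a para-oxygenated aryl group;
- five phenols that must stay protected until the last step.

The enabling feature is that C3a–C3 and C7a–O1 lie on adjacent carbons of ring A and that the next carbon, C7, already bears a carbon substituent. This is the product pattern of an ortho C–H alkylation with ipso etherification of an ortho-substituted aryl iodide, and the C2–C3 unit with its oxygen maps onto the epoxide of a chalcone.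

## Retrosynthesis

**19 ⇒ 18.** The five O–benzyl bonds are cut. Benzyl ethers are preferred to silyl ethers, which would not survive the hydroxide of the chalcone condensation or carbonate at 80 °C. They are preferred to methoxymethyl ethers, whose removal needs protic acid and sets formaldehyde free next to the nucleophilic C5. Pentabenzyl ether 18 can be unmasked by a Lewis acid with a cation scavenger, which spares the alkene and avoids base. The forward step must not benzylate C5 or open the C2–O1 bond.

**18 ⇒ 16 + 13 (through 17).** The bond between the C7 carbonyl carbon and the vinyl carbon is cut, which removes the sensitive enone and leaves aldehyde 16 and alkenyl triflate 13. An acylation at C7 would have to tell C7 from C5 and needs acid; building a deoxybenzoin and methylenating it is longer. The forward reaction must add to a hindered aldehyde without touching the C3 ketone or the acidic C3–H, and carbinol 17 must then be oxidised.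

**16 ⇒ 15.** The aldehyde is masked as a dioxolane. The acetal carbon is the ortho substituent that the annulation needs, it is stable to carbonate, and mild acid returns the aldehyde.

**15 ⇒ 5 + 10.** C3–C3a and C7a–O1 are cut. Cutting C2–C3 or O1–C2 instead would demand a ring A that already carries a carbon at C3a and three differentiated oxygens. This cut takes ring A back to iodide 5 with one free ortho C–H and takes the C2–C3 unit back to epoxy ketone 10. The benzylic C–O bond of 10 becomes O1–C2 unchanged, so C2 takes its configuration from the epoxide. Both precursors are three steps from purchasable material. The forward reaction must open 10 at the α-keto carbon, close the ring by C–O bond formation at C7a, and bring C3 from cis (14) to trans (15).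

**5 ⇒ 4 ⇒ 2 ⇒ 1.** The acetal, the formyl C–C bond and the two O–benzyl bonds are cut. Arene 2 is mirror-symmetric, so one formylation ortho to iodine fixes the whole pattern of ring A: the formyl carbon becomes C7, iodine marks C7a and the free position on its other side is C3a.

**10 ⇒ 9 ⇒ 7 + 8; 7 ⇒ 6.** The two epoxide C–O bonds are cut back to E-chalcone 9, whose enantioselective nucleophilic epoxidation sets the future C2. The C=C bond of 9 is cut to ketone 7 and aldehyde 8 (aldol condensation), and 7 comes from 6 by benzylation.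

**13 ⇒ 11.** The O–S bond of the enol triflate is cut back to ketone 11, which has only one enolisable position.

## Roads not taken

**Alternative 1:** Ring A itself is cut at C3a–C7a, C4–C5 and C6–C7, so that the benzene ring and the ring fusion arise in one [2+2+2] cyclotrimerisation. Forward, [Rh(cod)2]BF4 with BINAP would join the tethered diyne A1 (an ethynyl ether of the C2 carbinol linked through C3 to a silyloxyalkyne) with (ethynyloxy)triisopropylsilane A2 to give the trans-dihydrobenzofuran A3.
- Merits: the oxygenation of ring A is written into the alkynes, no aromatic substitution is needed, both stereocentres are set beforehand in an open chain, and rhodium-catalysed diyne–alkyne cyclotrimerisation is an established reaction type, which the annulation of step 8 is not.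
- Weak points: A1 combines an ethynyl ether of a secondary benzylic alcohol with a silyl ynol ether, two fragile alkyne classes, and needs a long preparation. The orientation of A2 in the rhodacycle is not secured by precedent, although repulsion between the silyloxy groups should favour the needed sense. A3 carries neither acyl group: its CH2OSi group must pass through an epimerisable aldehyde to the aryl ketone, and C7 must be acylated in competition with C5 on a silyl-protected ring.
- Comparison: the ring-forming event is the safer one, but the route is estimated at about twice the length. The chosen plan sets against this a key step that delivers the C3 aroyl group and the C7 carbon together with the ring.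

**Alternative 2:** C3–C3a and C2–C3 are cut, so that C3 is assembled from three pieces. Rh2(OAc)4 would turn diazoketone A4 into a carbenoid, 1,3,5-tris(benzyloxy)benzene A5 would attack it, and the resulting enol would be intercepted by aldehyde 8 bound to a chiral phosphoric acid, giving the β-hydroxy ketone A6.
- Merits: the whole carbon skeleton of the heterocycle, aryl ketone included, comes from three simple components in one step; the arene is symmetric, so there is no regiochemistry at that stage; in convergence it is at least the equal of the chosen plan.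
- Weak points: the interception must outrun the intramolecular proton shift that rearomatises the intermediate, which is not established for alkoxyarenes, and the acceptor-only carbenoid can also cyclopropanate the arene. A6 then needs one of two equivalent ortho benzyl ethers removed among six and ring closure by substitution at C2. There the C–O bond made under catalyst control is broken at a para-alkoxybenzylic carbon, so enantiopurity would rest on the enolisable C3. The C7 carbon is still missing.
- Comparison: the chosen plan keeps the C2–O bond intact from epoxide to target and has C7 in place from the start.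

**Alternative 3:** C2–C3 is cut. The aryldiazoacetate A7 with Rh2(S-PTTL)4 (dirhodium tetrakis[N-phthaloyl-(S)-tert-leucinate]) would give a carbenoid at C3 that inserts into the benzylic C–H bond of the aryl benzyl ether, and DBU in the same flask would epimerise C3 to the trans ester A8.
- Merits: this is the best-precedented key step of the four, and in certainty it is better than step 8.
- Weak points: A8 carries an ester where the aryl ketone is needed, to be converted at a centre that is enolisable and β to an aryloxide. It has no C7 carbon, so a late formylation or acylation must tell C7 from C5 in the presence of acid-sensitive silyl ethers. A7 itself needs a ring A with a carbon at C3a and differently protected oxygens, because a benzyl ether at C4 would compete for the carbenoid.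
- Comparison: the route is linear and estimated at six or more steps longer. The chosen plan sets against the better precedent its convergence and the fact that the aroyl group and C7 arrive with the ring. The insertion chemistry is kept as the fallback for step 8.

Key step: step 8

Remark on the chemistry (assumptions): compounds 1, 6, 8 and 11 are taken as purchasable, and poly-L-leucine is taken to give the (2R,3S)-epoxide of chalcone 9 as it does for the parent chalcone.

## Route

Step 1
Reactants: 1 5-iodoresorcinol
Product: 2 1,3-bis(benzyloxy)-5-iodobenzene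
Conditions: BnBr, K2CO3, DMF, 60 °C
Reagents that add atoms: benzyl bromide, BrCc1ccccc1
Why: Williamson etherification of both phenols; the aryl iodide is inert to carbonate.

Step 2
Reactants: 2 1,3-bis(benzyloxy)-5-iodobenzene
Product: 4 2,4-bis(benzyloxy)-6-iodobenzaldehyde, via aryl iminium chloride 3 (not isolated)
Conditions: POCl3, DMF, 0 to 70 °C; then ice-water
Reagents that add atoms: N,N-dimethylformamide, CN(C)C=O; water, O
Why: Vilsmeier–Haack formylation; the position ortho to iodine is para to one benzyloxy group and ortho to the other and should be attacked in preference to the position flanked by both ethers, as is usual for 3,5-dialkoxyhalobenzenes, and water hydrolyses iminium salt 3.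

Step 3
Reactants: 4 2,4-bis(benzyloxy)-6-iodobenzaldehyde
Product: 5 2-[2,4-bis(benzyloxy)-6-iodophenyl]-1,3-dioxolane
Conditions: HOCH2CH2OH, p-TsOH·H2O (cat.), toluene, reflux (Dean–Stark)
Reagents that add atoms: ethane-1,2-diol, OCCO
Why: Acid-catalysed acetalisation driven by azeotropic removal of water; the dioxolane is stable to carbonate and is the ortho substituent required in step 8.

Step 4
Reactants: 6 1-(2,4-dihydroxyphenyl)ethan-1-one
Product: 7 1-[2,4-bis(benzyloxy)phenyl]ethan-1-one
Conditions: BnBr, K2CO3, DMF, 80 °C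
Reagents that add atoms: benzyl bromide, BrCc1ccccc1
Why: Williamson etherification; heat and excess bromide are used because the 2-hydroxyl is chelated to the ketone.

Step 5
Reactants: 7 1-[2,4-bis(benzyloxy)phenyl]ethan-1-one; 8 4-(benzyloxy)benzaldehyde
Product: 9 (E)-1-[2,4-bis(benzyloxy)phenyl]-3-[4-(benzyloxy)phenyl]prop-2-en-1-one
Conditions: KOH, EtOH–THF, rt
Reagents that add atoms: none
Why: Claisen–Schmidt condensation of a methyl ketone with a non-enolisable aldehyde; the E alkene is the thermodynamic product.

Step 6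
Reactants: 9 (E)-1-[2,4-bis(benzyloxy)phenyl]-3-[4-(benzyloxy)phenyl]prop-2-en-1-one
Product: 10 [2,4-bis(benzyloxy)phenyl]{(2R,3S)-3-[4-(benzyloxy)phenyl]oxiran-2-yl}methanone
Conditions: poly-L-leucine, urea–H2O2, DBU, THF, rt
Reagents that add atoms: urea–hydrogen peroxide, NC(N)=O.OO
Why: Juliá–Colonna epoxidation; hydroperoxide adds to the enone bound to the amide N–H groups at the end of the polypeptide helix, which fixes the face of attack and sets both epoxide carbons (2R,3S), and fast ring closure keeps the trans geometry of 9; crystallisation should raise the enantiomeric purity.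

Step 7
Reactants: 11 1-[4-(benzyloxy)phenyl]ethan-1-one
Product: 13 1-[4-(benzyloxy)phenyl]ethenyl trifluoromethanesulfonate, via potassium enolate 12 (not isolated)
Conditions: KHMDS, THF, −78 °C; then PhNTf2, −78 to 0 °C
Reagents that add atoms: N-phenylbis(trifluoromethanesulfonimide), O=S(=O)(N(c1ccccc1)S(=O)(=O)C(F)(F)F)C(F)(F)F
Why: O-sulfonylation of a ketone enolate; 11 has a single enolisable position, so only one enol triflate can form.

Step 8
Reactants: 5 2-[2,4-bis(benzyloxy)-6-iodophenyl]-1,3-dioxolane; 10 [2,4-bis(benzyloxy)phenyl]{(2R,3S)-3-[4-(benzyloxy)phenyl]oxiran-2-yl}methanone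
Product: 15 [(2R,3R)-4,6-bis(benzyloxy)-2-[4-(benzyloxy)phenyl]-7-(1,3-dioxolan-2-yl)-2,3-dihydro-1-benzofuran-3-yl][2,4-bis(benzyloxy)phenyl]methanone, via cis-epimer 14 (not isolated)
Conditions: Pd(OAc)2 (cat.), tri(2-furyl)phosphine, norbornene, Cs2CO3, MeCN, 80 °C, 5 in slight excess; then DBU, rt
Reagents that add atoms: none
Why: Proposed new method: oxidative addition of 5 to zerovalent palladium, norbornene insertion and palladation of C3a–H give an aryl–norbornyl palladacycle of divalent palladium, which is expected to open 10 at the carbon α to the ketone in an SN2-type oxidative addition to tetravalent palladium (this carbon is activated like that of an α-halo ketone and is the site at which zerovalent palladium attacks epoxy ketones); reductive elimination then makes C3–C3a and β-carbon elimination expels norbornene from the now ortho-disubstituted arene. The closest known reaction type is the palladium/norbornene annulation of ortho-substituted aryl iodides with terminal epoxides to 2-substituted 2,3-dihydrobenzofurans, which goes with retention at the carbinol carbon; new here is an internal epoxide that carries a ketone. The dihydrofuran ring closes by C(aryl)–O reductive elimination at C7a from a six-membered aryl palladium alkoxide, and C2 keeps the epoxide configuration because its C–O bond is never broken. C3 is formed with inversion (cis-epimer 14) and is equilibrated through the ketone enolate by carbonate, and by DBU before work-up, to trans 15, in which the aroyl group lies anti to the C2 aryl group; loss of O1 from that enolate would be a reverse 5-endo-trig process and should be slow. The step needs opening at the α-keto rather than the benzylic carbon, which the carbonyl group and the absence of acid should secure; single alkylation at C3a and norbornene extrusion, which the dioxolane at C7 secures; and coupling faster than isomerisation of 10 to the 1,3-diketone, for which 5 is kept in excess so that zerovalent palladium is consumed by oxidative addition.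

Step 9
Reactants: 15 [(2R,3R)-4,6-bis(benzyloxy)-2-[4-(benzyloxy)phenyl]-7-(1,3-dioxolan-2-yl)-2,3-dihydro-1-benzofuran-3-yl][2,4-bis(benzyloxy)phenyl]methanone
Product: 16 (2R,3R)-4,6-bis(benzyloxy)-3-[2,4-bis(benzyloxy)benzoyl]-2-[4-(benzyloxy)phenyl]-2,3-dihydro-1-benzofuran-7-carbaldehyde
Conditions: PPTS, acetone–H2O, 40 °C
Reagents that add atoms: water, O
Why: Acid-catalysed acetal hydrolysis; the trioxygenated aryl group stabilises the oxocarbenium ion, so a weak acid that leaves the C2–O1 bond alone should suffice, and C3 is already in its stable trans arrangement.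

Step 10
Reactants: 16 (2R,3R)-4,6-bis(benzyloxy)-3-[2,4-bis(benzyloxy)benzoyl]-2-[4-(benzyloxy)phenyl]-2,3-dihydro-1-benzofuran-7-carbaldehyde; 13 1-[4-(benzyloxy)phenyl]ethenyl trifluoromethanesulfonate
Product: 17 [(2R,3R)-4,6-bis(benzyloxy)-2-[4-(benzyloxy)phenyl]-7-{2-[4-(benzyloxy)phenyl]-1-hydroxyprop-2-en-1-yl}-2,3-dihydro-1-benzofuran-3-yl][2,4-bis(benzyloxy)phenyl]methanone (both carbinol epimers)
Conditions: CrCl2, NiCl2 (cat.), DMF, rt
Reagents that add atoms: none
Why: Nozaki–Hiyama–Kishi reaction; the nickel-generated alkenylchromium species adds to aldehydes but not to ketones and is not basic enough to enolise C3; the new carbinol centre is not controlled and is removed in step 11.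

Step 11
Reactants: 17 [(2R,3R)-4,6-bis(benzyloxy)-2-[4-(benzyloxy)phenyl]-7-{2-[4-(benzyloxy)phenyl]-1-hydroxyprop-2-en-1-yl}-2,3-dihydro-1-benzofuran-3-yl][2,4-bis(benzyloxy)phenyl]methanone
Product: 18 1-{(2R,3R)-4,6-bis(benzyloxy)-3-[2,4-bis(benzyloxy)benzoyl]-2-[4-(benzyloxy)phenyl]-2,3-dihydro-1-benzofuran-7-yl}-2-[4-(benzyloxy)phenyl]prop-2-en-1-one
Conditions: Dess–Martin periodinane, NaHCO3, CH2Cl2, 0 °C to rt
Reagents that add atoms: none
Why: Dess–Martin oxidation of an allylic and benzylic alcohol; the hydrogen carbonate buffer protects the acid-sensitive carbinol and both epimers of 17 give the same enone.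

Step 12
Reactants: 18 1-{(2R,3R)-4,6-bis(benzyloxy)-3-[2,4-bis(benzyloxy)benzoyl]-2-[4-(benzyloxy)phenyl]-2,3-dihydro-1-benzofuran-7-yl}-2-[4-(benzyloxy)phenyl]prop-2-en-1-one
Product: 19 1-[(2R,3R)-3-(2,4-dihydroxybenzoyl)-4,6-dihydroxy-2-(4-hydroxyphenyl)-2,3-dihydro-1-benzofuran-7-yl]-2-(4-hydroxyphenyl)prop-2-en-1-one
Conditions: BCl3, C6HMe5, CH2Cl2, −78 °C; then MeOH
Reagents that add atoms: none
Why: Lewis-acid debenzylation of aryl benzyl ethers with pentamethylbenzene as a non-basic benzyl cation scavenger; the alkene and the ketones are not reduced and no phenoxide is formed, so the C6 hydroxyl should not add to the acrylophenone.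

## Compound list

1 | 5-iodoresorcinol (5-iodobenzene-1,3-diol) | Oc1cc(O)cc(I)c1 | starting material
2 | 1,3-bis(benzyloxy)-5-iodobenzene | Ic1cc(OCc2ccccc2)cc(OCc2ccccc2)c1 | intermediate
3 | N-{[2,4-bis(benzyloxy)-6-iodophenyl]methylidene}-N-methylmethanaminium chloride | C[N+](C)=Cc1c(I)cc(OCc2ccccc2)cc1OCc1ccccc1.[Cl-] | intermediate (not isolated)
4 | 2,4-bis(benzyloxy)-6-iodobenzaldehyde | O=Cc1c(I)cc(OCc2ccccc2)cc1OCc1ccccc1 | intermediate
5 | 2-[2,4-bis(benzyloxy)-6-iodophenyl]-1,3-dioxolane | Ic1cc(OCc2ccccc2)cc(OCc2ccccc2)c1C1OCCO1 | intermediate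
6 | 1-(2,4-dihydroxyphenyl)ethan-1-one | CC(=O)c1ccc(O)cc1O | starting material
7 | 1-[2,4-bis(benzyloxy)phenyl]ethan-1-one | CC(=O)c1ccc(OCc2ccccc2)cc1OCc1ccccc1 | intermediate
8 | 4-(benzyloxy)benzaldehyde | O=Cc1ccc(OCc2ccccc2)cc1 | starting material
9 | (E)-1-[2,4-bis(benzyloxy)phenyl]-3-[4-(benzyloxy)phenyl]prop-2-en-1-one | O=C(/C=C/c1ccc(OCc2ccccc2)cc1)c1ccc(OCc2ccccc2)cc1OCc1ccccc1 | intermediate
10 | [2,4-bis(benzyloxy)phenyl]{(2R,3S)-3-[4-(benzyloxy)phenyl]oxiran-2-yl}methanone | O=C(c1ccc(OCc2ccccc2)cc1OCc1ccccc1)[C@@H]1O[C@H]1c1ccc(OCc2ccccc2)cc1 | intermediate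
11 | 1-[4-(benzyloxy)phenyl]ethan-1-one | CC(=O)c1ccc(OCc2ccccc2)cc1 | starting material
12 | potassium 1-[4-(benzyloxy)phenyl]ethen-1-olate | [K+].[O-]C(=C)c1ccc(OCc2ccccc2)cc1 | intermediate (not isolated)
13 | 1-[4-(benzyloxy)phenyl]ethenyl trifluoromethanesulfonate | C=C(OS(=O)(=O)C(F)(F)F)c1ccc(OCc2ccccc2)cc1 | intermediate
14 | [(2R,3S)-4,6-bis(benzyloxy)-2-[4-(benzyloxy)phenyl]-7-(1,3-dioxolan-2-yl)-2,3-dihydro-1-benzofuran-3-yl][2,4-bis(benzyloxy)phenyl]methanone (2,3-cis) | C1(OCCO1)c1c(OCc3ccccc3)cc(OCc3ccccc3)c2c1O[C@@H](c1ccc(OCc3ccccc3)cc1)[C@H]2C(=O)c1ccc(OCc3ccccc3)cc1OCc1ccccc1 | intermediate (not isolated)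
15 | [(2R,3R)-4,6-bis(benzyloxy)-2-[4-(benzyloxy)phenyl]-7-(1,3-dioxolan-2-yl)-2,3-dihydro-1-benzofuran-3-yl][2,4-bis(benzyloxy)phenyl]methanone (2,3-trans) | C1(OCCO1)c1c(OCc3ccccc3)cc(OCc3ccccc3)c2c1O[C@@H](c1ccc(OCc3ccccc3)cc1)[C@@H]2C(=O)c1ccc(OCc3ccccc3)cc1OCc1ccccc1 | intermediate
16 | (2R,3R)-4,6-bis(benzyloxy)-3-[2,4-bis(benzyloxy)benzoyl]-2-[4-(benzyloxy)phenyl]-2,3-dihydro-1-benzofuran-7-carbaldehyde | O=Cc1c(OCc3ccccc3)cc(OCc3ccccc3)c2c1O[C@@H](c1ccc(OCc3ccccc3)cc1)[C@@H]2C(=O)c1ccc(OCc3ccccc3)cc1OCc1ccccc1 | intermediate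
17 | [(2R,3R)-4,6-bis(benzyloxy)-2-[4-(benzyloxy)phenyl]-7-{2-[4-(benzyloxy)phenyl]-1-hydroxyprop-2-en-1-yl}-2,3-dihydro-1-benzofuran-3-yl][2,4-bis(benzyloxy)phenyl]methanone (both carbinol epimers) | C=C(C(O)c1c(OCc3ccccc3)cc(OCc3ccccc3)c2c1O[C@@H](c1ccc(OCc3ccccc3)cc1)[C@@H]2C(=O)c1ccc(OCc3ccccc3)cc1OCc1ccccc1)c1ccc(OCc2ccccc2)cc1 | intermediate
18 | 1-{(2R,3R)-4,6-bis(benzyloxy)-3-[2,4-bis(benzyloxy)benzoyl]-2-[4-(benzyloxy)phenyl]-2,3-dihydro-1-benzofuran-7-yl}-2-[4-(benzyloxy)phenyl]prop-2-en-1-one | C=C(C(=O)c1c(OCc3ccccc3)cc(OCc3ccccc3)c2c1O[C@@H](c1ccc(OCc3ccccc3)cc1)[C@@H]2C(=O)c1ccc(OCc3ccccc3)cc1OCc1ccccc1)c1ccc(OCc2ccccc2)cc1 | intermediate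
19 | 1-[(2R,3R)-3-(2,4-dihydroxybenzoyl)-4,6-dihydroxy-2-(4-hydroxyphenyl)-2,3-dihydro-1-benzofuran-7-yl]-2-(4-hydroxyphenyl)prop-2-en-1-one (CNP0162111.1) | C=C(C(=O)c1c(O)cc(O)c2c1O[C@@H](c1ccc(O)cc1)[C@@H]2C(=O)c1ccc(O)cc1O)c1ccc(O)cc1 | target

## Step count and risk

Total: 12 steps. Longest linear sequence: 8 steps (1, 2, 3, 8, 9, 10, 11, 12; the epoxide branch 4, 5, 6 is equally long).

**Step 8 (key step, proposed new method).**
- What may go wrong: ring opening of an internal epoxide at a secondary carbon by a hindered palladacycle may be too slow. The epoxy ketone would then be consumed by isomerisation to the 1,3-diketone at zerovalent palladium. The β-oxido ketone formed after opening could also fragment by retro-aldol cleavage before C–O reductive elimination. Palladation at C3a next to the C4 benzyloxy group may be slow as well, leading to reduction or homocoupling of the iodide.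
- Fallback (known chemistry; the ring is closed at C2–C3 by carbenoid C–H insertion): it sets out from 4 and 7 and comes back at 14, and so at 15.
  - Copper-catalysed hydroxylation of 4 (CuI, 1,10-phenanthroline, KOH, DMSO–H2O) would give 2,4-bis(benzyloxy)-6-hydroxybenzaldehyde F1.
  - Iodination ortho to the chelated hydroxyl (BnMe3N·ICl2, CaCO3, CH2Cl2–MeOH) would give 4,6-bis(benzyloxy)-2-hydroxy-3-iodobenzaldehyde F2, in which iodine marks C3a.
  - O-Alkylation with 4-(benzyloxy)benzyl chloride (K2CO3, DMF) would give 4,6-bis(benzyloxy)-2-{[4-(benzyloxy)phenyl]methoxy}-3-iodobenzaldehyde F3, and acetalisation as in step 3 would give 2-[4,6-bis(benzyloxy)-2-{[4-(benzyloxy)phenyl]methoxy}-3-iodophenyl]-1,3-dioxolane F4.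
  - Palladium-catalysed α-arylation of ketone 7 with F4 (Pd2(dba)3, XPhos, NaOt-Bu, toluene, 80 °C) would give 2-[4,6-bis(benzyloxy)-2-{[4-(benzyloxy)phenyl]methoxy}-3-(1,3-dioxolan-2-yl)phenyl]-1-[2,4-bis(benzyloxy)phenyl]ethan-1-one F5.
  - Diazo transfer (4-acetamidobenzenesulfonyl azide, DBU, MeCN) would give 2-[4,6-bis(benzyloxy)-2-{[4-(benzyloxy)phenyl]methoxy}-3-(1,3-dioxolan-2-yl)phenyl]-1-[2,4-bis(benzyloxy)phenyl]-2-diazoethan-1-one F6.
  - Rh2(S-PTTL)4 or its enantiomer, whichever delivers 2R, in toluene at low temperature should insert the carbenoid into the 4-(benzyloxy)benzylic C–H bond to give 14, which DBU converts into 15.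
  - The weakness of this fallback is competition from the less electron-rich benzyl ether at C4.

**Step 6.**
- What may go wrong: low enantioselectivity or slow conversion, because 9 is an electron-rich enone and its 2-benzyloxy group twists the aroyl group and may hinder binding to the polypeptide.
- Fallback (the epoxide is built by C–C bond formation instead of enone epoxidation): it sets out from 8 and comes back at 10. Asymmetric sulfonium ylide epoxidation of 8 with the camphor-derived chiral sulfonium salt of N,N-diethyl-2-bromoacetamide (base, EtOH, low temperature; the enantiomer of the salt chosen for 2R,3S) would give (2R,3S)-3-[4-(benzyloxy)phenyl]-N,N-diethyloxirane-2-carboxamide F7. Addition of 2,4-bis(benzyloxy)phenyllithium (from the aryl bromide and n-BuLi, THF, −78 °C) to the amide would give 10.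

**Step 10.**
- What may go wrong: slow addition to the electron-rich aldehyde flanked by two ortho oxygens, with loss of triflate 13 by hydrolysis or homocoupling, and ionisation of the very electron-rich carbinol on work-up.
- Fallback (benzyl addition and methylenation instead of alkenyl addition): it sets out from 16 and comes back at 18.
  - Addition of 4-(benzyloxy)benzylzinc chloride (from the benzyl chloride, Zn and LiCl; MgCl2, THF), which adds to aldehydes and not to ketones, would give [(2R,3R)-4,6-bis(benzyloxy)-2-[4-(benzyloxy)phenyl]-7-{2-[4-(benzyloxy)phenyl]-1-hydroxyethyl}-2,3-dihydro-1-benzofuran-3-yl][2,4-bis(benzyloxy)phenyl]methanone F8.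
  - Dess–Martin oxidation would give 1-{(2R,3R)-4,6-bis(benzyloxy)-3-[2,4-bis(benzyloxy)benzoyl]-2-[4-(benzyloxy)phenyl]-2,3-dihydro-1-benzofuran-7-yl}-2-[4-(benzyloxy)phenyl]ethan-1-one F9.
  - Mannich-type α-methylenation of the only α-methylene ketone (bis(dimethylamino)methane, Ac2O, 60 °C) would give 18.

**Step 12.**
- What may go wrong: Friedel–Crafts transfer of benzyl cations to C5 of ring A; opening of the C2–O1 bond by the Lewis acid, followed by reclosure onto the wrong hydroxyl; and addition of chloride or of the C6 hydroxyl to the acrylophenone during quench.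
- Fallback (the enone is masked and the benzyl groups are removed by hydrogenolysis): it sets out from 18 and comes back at 19.
  - Conjugate addition of dimethylamine (THF, rt) would give 1-{(2R,3R)-4,6-bis(benzyloxy)-3-[2,4-bis(benzyloxy)benzoyl]-2-[4-(benzyloxy)phenyl]-2,3-dihydro-1-benzofuran-7-yl}-2-[4-(benzyloxy)phenyl]-3-(dimethylamino)propan-1-one F10.
  - Hydrogenolysis of its hydrochloride (H2, Pd/C, EtOAc–MeOH) would give 1-[(2R,3R)-3-(2,4-dihydroxybenzoyl)-4,6-dihydroxy-2-(4-hydroxyphenyl)-2,3-dihydro-1-benzofuran-7-yl]-3-(dimethylamino)-2-(4-hydroxyphenyl)propan-1-one F11, handled as its hydrochloride.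
  - Gentle warming of this salt in MeCN should eliminate dimethylamine and release 19 without base.
  - The fallback carries two risks of its own: premature loss of the amine during hydrogenolysis, which would expose the alkene to reduction, and hydrogenolysis of the benzylic C2–O1 bond.

## Further compounds

F1 | step 8 | 2,4-bis(benzyloxy)-6-hydroxybenzaldehyde | O=Cc1c(O)cc(OCc2ccccc2)cc1OCc1ccccc1
F2 | step 8 | 4,6-bis(benzyloxy)-2-hydroxy-3-iodobenzaldehyde | O=Cc1c(O)c(I)c(OCc2ccccc2)cc1OCc1ccccc1
F3 | step 8 | 4,6-bis(benzyloxy)-2-{[4-(benzyloxy)phenyl]methoxy}-3-iodobenzaldehyde | O=Cc1c(OCc2ccc(OCc3ccccc3)cc2)c(I)c(OCc2ccccc2)cc1OCc1ccccc1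
F4 | step 8 | 2-[4,6-bis(benzyloxy)-2-{[4-(benzyloxy)phenyl]methoxy}-3-iodophenyl]-1,3-dioxolane | Ic1c(OCc2ccc(OCc3ccccc3)cc2)c(C2OCCO2)c(OCc2ccccc2)cc1OCc1ccccc1
F5 | step 8 | 2-[4,6-bis(benzyloxy)-2-{[4-(benzyloxy)phenyl]methoxy}-3-(1,3-dioxolan-2-yl)phenyl]-1-[2,4-bis(benzyloxy)phenyl]ethan-1-one | O=C(Cc1c(OCc2ccc(OCc3ccccc3)cc2)c(C2OCCO2)c(OCc2ccccc2)cc1OCc1ccccc1)c1ccc(OCc2ccccc2)cc1OCc1ccccc1
F6 | step 8 | 2-[4,6-bis(benzyloxy)-2-{[4-(benzyloxy)phenyl]methoxy}-3-(1,3-dioxolan-2-yl)phenyl]-1-[2,4-bis(benzyloxy)phenyl]-2-diazoethan-1-one | O=C(C(=[N+]=[N-])c1c(OCc2ccc(OCc3ccccc3)cc2)c(C2OCCO2)c(OCc2ccccc2)cc1OCc1ccccc1)c1ccc(OCc2ccccc2)cc1OCc1ccccc1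
F7 | step 6 | (2R,3S)-3-[4-(benzyloxy)phenyl]-N,N-diethyloxirane-2-carboxamide | CCN(CC)C(=O)[C@@H]1O[C@H]1c1ccc(OCc2ccccc2)cc1
F8 | step 10 | [(2R,3R)-4,6-bis(benzyloxy)-2-[4-(benzyloxy)phenyl]-7-{2-[4-(benzyloxy)phenyl]-1-hydroxyethyl}-2,3-dihydro-1-benzofuran-3-yl][2,4-bis(benzyloxy)phenyl]methanone (both carbinol epimers) | OC(Cc1ccc(OCc2ccccc2)cc1)c1c(OCc3ccccc3)cc(OCc3ccccc3)c2c1O[C@@H](c1ccc(OCc3ccccc3)cc1)[C@@H]2C(=O)c1ccc(OCc3ccccc3)cc1OCc1ccccc1
F9 | step 10 | 1-{(2R,3R)-4,6-bis(benzyloxy)-3-[2,4-bis(benzyloxy)benzoyl]-2-[4-(benzyloxy)phenyl]-2,3-dihydro-1-benzofuran-7-yl}-2-[4-(benzyloxy)phenyl]ethan-1-one | O=C(Cc1ccc(OCc2ccccc2)cc1)c1c(OCc3ccccc3)cc(OCc3ccccc3)c2c1O[C@@H](c1ccc(OCc3ccccc3)cc1)[C@@H]2C(=O)c1ccc(OCc3ccccc3)cc1OCc1ccccc1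
F10 | step 12 | 1-{(2R,3R)-4,6-bis(benzyloxy)-3-[2,4-bis(benzyloxy)benzoyl]-2-[4-(benzyloxy)phenyl]-2,3-dihydro-1-benzofuran-7-yl}-2-[4-(benzyloxy)phenyl]-3-(dimethylamino)propan-1-one (both epimers at the new centre) | CN(C)CC(C(=O)c1c(OCc3ccccc3)cc(OCc3ccccc3)c2c1O[C@@H](c1ccc(OCc3ccccc3)cc1)[C@@H]2C(=O)c1ccc(OCc3ccccc3)cc1OCc1ccccc1)c1ccc(OCc2ccccc2)cc1
F11 | step 12 | 1-[(2R,3R)-3-(2,4-dihydroxybenzoyl)-4,6-dihydroxy-2-(4-hydroxyphenyl)-2,3-dihydro-1-benzofuran-7-yl]-3-(dimethylamino)-2-(4-hydroxyphenyl)propan-1-one (both epimers at the amine-bearing chain centre) | CN(C)CC(C(=O)c1c(O)cc(O)c2c1O[C@@H](c1ccc(O)cc1)[C@@H]2C(=O)c1ccc(O)cc1O)c1ccc(O)cc1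
A1 | alternative 1 | tert-butyl{[(2S,3R)-3-(ethynyloxy)-2-({[tri(propan-2-yl)silyl]oxy}ethynyl)-3-(4-{[tri(propan-2-yl)silyl]oxy}phenyl)propyl]oxy}dimethylsilane | C#CO[C@@H](c1ccc(O[Si](C(C)C)(C(C)C)C(C)C)cc1)[C@H](CO[Si](C)(C)C(C)(C)C)C#CO[Si](C(C)C)(C(C)C)C(C)C
A2 | alternative 1 | (ethynyloxy)tri(propan-2-yl)silane | C#CO[Si](C(C)C)(C(C)C)C(C)C
A3 | alternative 1 | (2R,3S)-3-({[tert-butyl(dimethyl)silyl]oxy}methyl)-4,6-bis{[tri(propan-2-yl)silyl]oxy}-2-(4-{[tri(propan-2-yl)silyl]oxy}phenyl)-2,3-dihydro-1-benzofuran (2,3-trans) | c1c(O[Si](C(C)C)(C(C)C)C(C)C)cc(O[Si](C(C)C)(C(C)C)C(C)C)c2c1O[C@@H](c1ccc(O[Si](C(C)C)(C(C)C)C(C)C)cc1)[C@@H]2CO[Si](C)(C)C(C)(C)C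
A4 | alternative 2 | 1-[2,4-bis(benzyloxy)phenyl]-2-diazoethan-1-one | [N-]=[N+]=CC(=O)c1ccc(OCc2ccccc2)cc1OCc1ccccc1
A5 | alternative 2 | 1,3,5-tris(benzyloxy)benzene | c1c(OCc2ccccc2)cc(OCc2ccccc2)cc1OCc1ccccc1
A6 | alternative 2 | (2R,3R)-1-[2,4-bis(benzyloxy)phenyl]-3-[4-(benzyloxy)phenyl]-3-hydroxy-2-[2,4,6-tris(benzyloxy)phenyl]propan-1-one | c1(OCc2ccccc2)cc(OCc2ccccc2)cc(OCc2ccccc2)c1[C@@H](C(=O)c1ccc(OCc2ccccc2)cc1OCc1ccccc1)[C@@H](O)c1ccc(OCc2ccccc2)cc1
A7 | alternative 3 | ethyl 2-[2,4-bis{[tert-butyl(dimethyl)silyl]oxy}-6-{[4-({[tert-butyl(dimethyl)silyl]oxy})phenyl]methoxy}phenyl]-2-diazoacetate | CCOC(=O)C(=[N+]=[N-])c1c(OCc2ccc(O[Si](C)(C)C(C)(C)C)cc2)cc(O[Si](C)(C)C(C)(C)C)cc1O[Si](C)(C)C(C)(C)C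
A8 | alternative 3 | ethyl (2R,3R)-4,6-bis{[tert-butyl(dimethyl)silyl]oxy}-2-(4-{[tert-butyl(dimethyl)silyl]oxy}phenyl)-2,3-dihydro-1-benzofuran-3-carboxylate | c1c(O[Si](C)(C)C(C)(C)C)cc(O[Si](C)(C)C(C)(C)C)c2c1O[C@@H](c1ccc(O[Si](C)(C)C(C)(C)C)cc1)[C@@H]2C(=O)OCC
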